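The route rests on cutting the bridge CH2 on C6 of the dearomatised acetylfilicinic ring from the central butyrylphloroglucinol ring. The key step copies the presumed biosynthesis. Enantiopure C6–H acid 8 is loaded in the flask with one carbon (Mannich) and collapses to the 6-methylene trione 17, a quinone-methide-type acceptor flanked by C1=O and C5=O. Trione 17 is captured by the only free aromatic C–H of chromene–phloroglucinol dimer 15. One operation installs the bridge carbon, forms both its C–C bonds and unites all three rings without protecting groups. Both precursors are unprotected polyphenols. The C4 stereocentre comes from esterase desymmetrisation of a prochiral malonate and a polyketide-type Claisen ring closure.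

Key step: step 6

Remark on the chemistry: the enolised β-triketone and phenol rings are written in the tautomer of the target SMILES. The tautomers interconvert freely and none involves the quaternary C4, the only stereocentre. Numbering of the dearomatised ring: C1(=O), C2(acetyl), C3(OH), C4(methyl, geranyl), C5(OH), C6.

Step 1
Reactants: 1 dimethyl 2-methylmalonate; 2 geranyl bromide, (E)-1-bromo-3,7-dimethylocta-2,6-diene
Product: 3 dimethyl 2-[(2E)-3,7-dimethylocta-2,6-dien-1-yl]-2-methylmalonate
Conditions: NaH, THF, 0 °C; then 2, 0 °C → rt
Reagents that add atoms: none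
Why: Malonic ester alkylation, in which SN2 attack of the sodium enolate on the primary allylic bromide should occur without allylic transposition and with retention of the E-alkene, and the quaternary carbon formed is still prochiral because its two ester groups are identical.

Step 2
Reactants: 3 dimethyl 2-geranyl-2-methylmalonate
Product: 4 (R,E)-2-(methoxycarbonyl)-2,5,9-trimethyldeca-4,8-dienoic acid
Conditions: pig liver esterase, 0.1 M phosphate buffer pH 7.5–DMSO (9:1), 25 °C, pH-stat (1 M NaOH); then 1 M HCl, EtOAc
Reagents that add atoms: water, O
Why: Enzymatic desymmetrisation of a prochiral α,α-disubstituted malonate by a serine esterase (carboxylesterase class), in which, by analogy with long-chain 2-alkyl-2-methylmalonates, the geranyl chain should occupy the large hydrophobic pocket so that only the pro-S ester is hydrolysed, which sets the quaternary centre as R, and the anionic half-ester is not hydrolysed further.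

Step 3
Reactants: 4 (R)-half-ester; 5 acetylacetone (pentane-2,4-dione)
Product: 8 (R)-2-acetyl-4-geranyl-3,5-dihydroxy-4-methylcyclohexa-2,5-dien-1-one, via acid chloride 6 (not isolated), via triketo ester 7 (not isolated)
Conditions: (i) 1-chloro-N,N,2-trimethylprop-1-en-1-amine, CH2Cl2, 0 °C → rt, evaporate; (ii) 5 (3 equiv), NaH then n-BuLi, THF, 0 °C; 6 added at −78 °C → rt, then 50 °C; 1 M HCl
Reagents that add atoms: none
Why: Terminal (γ) C-acylation of a β-diketone dianion by the acid chloride, which is far more reactive than the hindered methyl ester, followed by polyketide-type Claisen (Dieckmann) cyclisation of the 3,5,7-triketo ester, in which the aldol alternative is blocked by the quaternary carbon, gem-disubstitution favours closure and any O-closed pyranone can reopen with methoxide; the stereocentre is untouched and its sense is carried over because the acid carbon becomes C5 (next to C6–H) and the ester carbon becomes C3 (next to C2–acetyl).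

Step 4
Reactants: 9 1-(2,4,6-trihydroxyphenyl)butan-1-one (phlorbutyrophenone); 10 3-methylbut-2-enal (prenal)
Product: 12 1-(5,7-dihydroxy-2,2-dimethyl-2H-chromen-8-yl)butan-1-one, via prenylidene quinone methide 11 (not isolated)
Conditions: ethylenediammonium diacetate (10 mol %), xylene, reflux, water separator
Reagents that add atoms: none
Why: Knoevenagel-type condensation at a ring C–H followed by oxa-6π electrocyclisation of the o-quinone methide (formal [3+3] chromenylation, known for acylphloroglucinols), where closure through the oxygen ortho to the acyl group gives the 8-acyl chromene, and the 6-acyl regioisomer and any bis-chromene are to be removed by chromatography.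

Step 5
Reactants: 12 8-butanoyl-5,7-dihydroxy-2,2-dimethylchromene; 9 phlorbutyrophenone
Product: 15 1-{3-[(8-butanoyl-5,7-dihydroxy-2,2-dimethyl-2H-chromen-6-yl)methyl]-2,4,6-trihydroxyphenyl}butan-1-one, via chromene Mannich salt 13 (not isolated), via chromene quinone methide 14 (not isolated)
Conditions: Me2N+=CH2 I− (1.0 equiv), CH2Cl2, rt; evaporate; 9 (3 equiv), NaOAc, 1,4-dioxane, 90 °C
Reagents that add atoms: N,N-dimethylmethyleneiminium iodide, C=[N+](C)C.[I-]
Why: Mannich aminomethylation at C6, the only free aromatic position of 12, then thermal loss of dimethylamine to o-quinone methide 14 and Friedel–Crafts-type conjugate addition of 9, whose excess should suppress double alkylation, which is the established Mannich-base route to unsymmetrical methylene-bridged acylphloroglucinols.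

Step 6
Reactants: 8 (R)-acetyl geranyl-methyl filicinic acid; 15 chromene–phloroglucinol dimer
Product: 18 target CNP0103039.1, via filicinic Mannich salt 16 (not isolated), via methylene trione 17 (not isolated)
Conditions: Me2N+=CH2 I− (0.98 equiv), MeCN, 0 °C → rt; then 15 (1.05 equiv), NaOAc, MeCN–THF, 40 °C
Reagents that add atoms: N,N-dimethylmethyleneiminium iodide, C=[N+](C)C.[I-]
Why: The enol carbon C6 of 8, the only C–H of the vinylogous-acid ring, attacks the iminium ion (Mannich reaction), so the whole one-carbon unit is fixed on this partner as the stable ammonium salt 16 before 15 is added; acetate then deprotonates the acidic β-triketone and E1cB loss of dimethylamine releases the 6-methylene trione 17, whose exocyclic C=CH2 is activated by both C1=O and C5=O. The central ring of 15 adds through its only unsubstituted aromatic carbon, which lies between two hydroxyl groups, in a Friedel–Crafts-type Michael addition, and tautomerisation restores both the arene and the enolised triketone. The closest known reaction types are the Mannich-base/quinone-methide coupling used for unsymmetrical methylene-bridged acylphloroglucinols and the addition of acylphloroglucinols to alkylidene β-triketones, and the step mirrors the presumed biosynthetic bridge formation. No ring is closed and no stereocentre is created; C4 is quaternary and non-enolisable and no bond to it is broken, so its R configuration is carried through unchanged. The step needs cross- over homo-coupling and C- over O-alkylation: the first is secured by the sequential loading (no free 8 and no free iminium salt remain when 17 is released) and by 15 having a single nucleophilic C–H, the second by the reversibility of O-addition and by rearomatisation after C-addition. Hetero-Diels–Alder capture of 17 by the geranyl or chromene alkenes and retro-Michael scrambling of the bridge already present should be held back by the low temperature and the weak base.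

Compound list
1 | dimethyl 2-methylmalonate | COC(=O)C(C)C(=O)OC | starting material
2 | geranyl bromide | BrC/C=C(\C)CCC=C(C)C | starting material
3 | dimethyl 2-geranyl-2-methylmalonate | COC(=O)C(C)(C/C=C(\C)CCC=C(C)C)C(=O)OC | intermediate
4 | (R,E)-2-(methoxycarbonyl)-2,5,9-trimethyldeca-4,8-dienoic acid | OC(=O)[C@@](C)(C/C=C(\C)CCC=C(C)C)C(=O)OC | intermediate
5 | acetylacetone | CC(=O)CC(C)=O | starting material
6 | methyl (S,E)-2-(chlorocarbonyl)-2,5,9-trimethyldeca-4,8-dienoate (same spatial arrangement as 4) | ClC(=O)[C@@](C)(C/C=C(\C)CCC=C(C)C)C(=O)OC | intermediate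
7 | methyl (R)-2-geranyl-2-methyl-3,5,7-trioxooctanoate | CC(=O)CC(=O)CC(=O)[C@@](C)(C/C=C(\C)CCC=C(C)C)C(=O)OC | intermediate
8 | (R)-2-acetyl-4-geranyl-3,5-dihydroxy-4-methylcyclohexa-2,5-dien-1-one | O=C1C=C(O)[C@@](C)(C/C=C(\C)CCC=C(C)C)C(O)=C1C(C)=O | intermediate
9 | 1-(2,4,6-trihydroxyphenyl)butan-1-one | CCCC(=O)c1c(O)cc(O)cc1O | starting material
10 | 3-methylbut-2-enal | CC(C)=CC=O | starting material
11 | 2-butanoyl-3,5-dihydroxy-6-(3-methylbut-2-enylidene)cyclohexa-2,4-dien-1-one | CCCC(=O)C1=C(O)C=C(O)C(=CC=C(C)C)C1=O | intermediate
12 | 1-(5,7-dihydroxy-2,2-dimethyl-2H-chromen-8-yl)butan-1-one | CCCC(=O)c1c(O)cc(O)c2C=CC(C)(C)Oc12 | intermediate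
13 | (8-butanoyl-5,7-dihydroxy-2,2-dimethyl-2H-chromen-6-yl)methyl-dimethylammonium iodide | CCCC(=O)c1c(O)c(C[NH+](C)C)c(O)c2C=CC(C)(C)Oc12.[I-] | intermediate
14 | 8-butanoyl-7-hydroxy-2,2-dimethyl-6-methylidene-2H-chromen-5(6H)-one | CCCC(=O)C1=C(O)C(=C)C(=O)C2=C1OC(C)(C)C=C2 | intermediate
15 | 1-{3-[(8-butanoyl-5,7-dihydroxy-2,2-dimethyl-2H-chromen-6-yl)methyl]-2,4,6-trihydroxyphenyl}butan-1-one | CCCC(=O)c1c(O)cc(O)c(Cc2c(O)c3c(c(C(=O)CCC)c2O)OC(C)(C)C=C3)c1O | intermediate
16 | [(R)-3-acetyl-5-geranyl-4,6-dihydroxy-5-methyl-2-oxocyclohexa-3,6-dien-1-yl]methyl-dimethylammonium iodide (C6 Mannich salt of 8) | C[NH+](C)CC1=C(O)[C@@](C)(C/C=C(\C)CCC=C(C)C)C(O)=C(C(C)=O)C1=O.[I-] | intermediate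
17 | 2-acetyl-4-geranyl-3-hydroxy-4-methyl-6-methylidenecyclohex-2-ene-1,5-dione (C4 arranged as in 8; descriptor S because C5 is now a ketone) | C=C1C(=O)[C@@](C)(C/C=C(\C)CCC=C(C)C)C(O)=C(C(C)=O)C1=O | intermediate
18 | CNP0103039.1, (R) at C4 of the dearomatised ring | CCCC(=O)c1c(O)c(CC2=C(O)[C@@](C)(C/C=C(\C)CCC=C(C)C)C(O)=C(C(C)=O)C2=O)c(O)c(Cc2c(O)c3c(c(C(=O)CCC)c2O)OC(C)(C)C=C3)c1O | target

Total step count: 6
Longest linear sequence: 4 steps (1 → 2 → 3 → 6); the second branch is 4 → 5 → 6.

Steps most likely to fail

1. Step 6. The methide may be released too early or too slowly. It could then be consumed by self-condensation or by hetero-Diels–Alder reaction with the alkenes. The liberated dimethylamine may condense with the acetyl group, and the bridge already present may scramble by retro-Michael cleavage. The fallback sets out from 8 and uses an isolated, amine-free methide precursor. Three-component sulfonylmethylation of 8 with paraformaldehyde and p-toluenesulfinic acid (aq. EtOH, rt) should give the crystalline sulfone (S)-2-acetyl-4-geranyl-3,5-dihydroxy-4-methyl-6-(tosylmethyl)cyclohexa-2,5-dien-1-one F1, which is purified. F1 is added slowly at 0 °C to the pre-formed caesium phenolate of 15 in THF. It should lose sulfinate, and the methide, kept at low concentration by the addition rate, should be captured at the same aromatic carbon. The fallback comes back to the route at 18.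

2. Step 3. The dianion may be O-acylated or acylated twice, it may attack the methyl ester, and the ring may close through oxygen instead of carbon. The fallback sets out from 5 and 6. It replaces the strongly basic dianion by a neutral silyl dienol ether and separates chain building from ring closure. Compound 5 is silylated (Me3SiCl, Et3N) to 4-(trimethylsilyloxy)pent-3-en-2-one F2, then again (LDA, Me3SiCl) to 2,4-bis(trimethylsilyloxy)penta-1,3-diene F3. F3 should attack 6 through its terminal carbon in CH2Cl2 (−78 °C → rt) without base. Mild aqueous work-up gives 7, which is now isolated. Separate Claisen closure with Mg(OMe)2 or NaOMe in MeOH comes back to the route at 8.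

3. Step 2. The enzyme may discriminate poorly between the two enantiotopic ester groups, or the very lipophilic substrate may turn over slowly. The fallback sets out from 3. One equivalent of KOH in MeOH gives racemic 2-(methoxycarbonyl)-2,5,9-trimethyldeca-4,8-dienoic acid F4. This acid is resolved classically by fractional crystallisation of the 1-phenylethylammonium salt of the (R)-acid F5; the amine enantiomer used is that whose salt with the R acid is the less soluble one. Acidification comes back to the route at 4. The unwanted acid can be re-esterified to achiral 3 and recycled.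

Further compounds
F1 | step 6 | (S)-2-acetyl-4-geranyl-3,5-dihydroxy-4-methyl-6-(tosylmethyl)cyclohexa-2,5-dien-1-one | Cc1ccc(cc1)S(=O)(=O)CC1=C(O)[C@@](C)(C/C=C(\C)CCC=C(C)C)C(O)=C(C(C)=O)C1=O
F2 | step 3 | 4-(trimethylsilyloxy)pent-3-en-2-one | CC(=O)C=C(C)O[Si](C)(C)C
F3 | step 3 | 2,4-bis(trimethylsilyloxy)penta-1,3-diene | C=C(O[Si](C)(C)C)C=C(C)O[Si](C)(C)C
F4 | step 2 | racemic (E)-2-(methoxycarbonyl)-2,5,9-trimethyldeca-4,8-dienoic acid | OC(=O)C(C)(C/C=C(\C)CCC=C(C)C)C(=O)OC
F5 | step 2 | 1-phenylethylammonium (R,E)-2-(methoxycarbonyl)-2,5,9-trimethyldeca-4,8-dienoate (the amine, a single enantiomer, is drawn without its configuration) | [O-]C(=O)[C@@](C)(C/C=C(\C)CCC=C(C)C)C(=O)OC.CC([NH3+])c1ccccc1
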